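# Proposed synthesis of 3,5,6-tribromo-1H-indole (14) by annulation of 4,5-dibromobenzyne with a glycine ester

## The problem

3,5,6-Tribromo-1H-indole (14) is a flat, achiral bicycle in which a benzene ring (ring A) is fused to a pyrrole ring (ring B) through C3a and C7a, with bromine at C3 of ring B and at C5 and C6 of ring A. With no stereocentre present, the whole task is positional control of three bromines. The C3 bromine is the easy one, because C3 is the site at which an indole takes an electrophile of its own accord. The vicinal C5/C6 pair is the real difficulty: electrophilic bromination of an indole neither separates C5 from C6 cleanly nor stops at exactly these two positions, so both bromines must sit on the six-membered ring before ring B exists. The aryl C–Br bonds then travel through the whole route and exclude alkyllithiums above cryogenic temperature, dissolving or low-valent metals, and palladium with hydrogen, while the free N–H 3-bromoindole is sensitive to acid and light and should be uncovered last. A short solution is possible because ring A is locally symmetric: the fusion carbons C7a and C3a are neighbours, each followed by a C–H (C7, C4) and then by a C–Br (C6, C5), so that a mirror plane runs through the C3a–C7a and C5–C6 bonds. The two fusion carbons can therefore be the two carbons of the symmetric aryne 4,5-dibromobenzyne (8), and N1, C2 and C3 map onto the N–CH2–C(=O) unit of a glycine ester.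

## Retrosynthesis

**N1–S bond.** Target 14 is traced back to 3,5,6-tribromo-1-tosyl-1H-indole (13) by cutting the N1–S bond. The sulfonyl group is kept to the end for three reasons: it is the group that makes the ring-forming step possible, it tames the indole during bromination, and 13 is a robust form in which to carry the 3-bromoindole. The forward reaction only has to remove an arenesulfonyl group from a weakly basic indole nitrogen under non-acidic conditions that leave the C–Br bonds alone.

**C3–Br bond.** Compound 13 is cut at C3–Br to 5,6-dibromo-1-tosyl-1H-indole (12). Bringing this bromine in earlier would expose a reactive C–Br bond α to a carbonyl or an alcohol in the preceding steps. Placed here it uses the innate C3 selectivity of the indole. The forward reaction must stop after one bromination, which the deactivated N-sulfonyl nucleus favours.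

**C2=C3 double bond.** Indole 12 is related by functional-group change only to (±)-5,6-dibromo-1-tosylindolin-3-ol (11) and then to 5,6-dibromo-1-tosylindolin-3-one (10). No skeletal bond is involved. The ketone at C3 is the direct outcome of the ring closure, and reduction followed by dehydration brings C3 to the indole oxidation level.

**N1–C7a and C3–C3a bonds.** Ketone 10 is cut at both bonds that join ring B to ring A. This gives methyl N-tosylglycinate (7), which holds N1, C2 and C3, and aryne 8, generated from 4,5-dibromo-2-(trimethylsilyl)phenyl trifluoromethanesulfonate (6). Cutting only one of the two bonds (an N-arylation of a 1,2-dihaloarene, or a Friedel–Crafts closure alone) would require a tetrasubstituted benzene with two differentiated neighbouring positions. The double cut needs only a symmetric aryne and so removes the regiochemical question. The forward reaction must add the sulfonamide nitrogen to the aryne, let the resulting aryl anion (9) acylate on the ester before it is protonated, and keep a second aryne from attacking the enolisable product.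

**C–Si and O–S bonds of the aryne precursor.** Triflate 6 is traced to 4,5-dibromo-2-iodophenol (2). The silyl group is first placed on oxygen, giving (4,5-dibromo-2-iodophenoxy)trimethylsilane (3), and is then moved to carbon through aryllithium 4 and phenoxide 5 by a retro-Brook shift before triflation. Metalation must occur ortho to oxygen in the presence of two bromines, so the position is marked with iodine, which exchanges much faster than bromine. A third bromine could not be told apart reliably, and directed deprotonation with a strong base would attack the C–Br bonds.

**C–I bond.** Iodophenol 2 is cut at C–I to 3,4-dibromophenol (1). The hydroxyl group directs ortho because the para position is occupied, and the ortho position next to bromine is hindered, so a single electrophilic iodination should give the required isomer.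

## Roads not taken

Alternative 1: The cut is made in ring A, at C3a–C4 and C7–C7a, so that the six-membered ring is built on a preformed five-membered nitrogen ring.
- Forward step: 3,4-dibromothiophene 1,1-dioxide A1 would act as an electron-poor diene towards the enecarbamate double bond of tert-butyl 2,3-dihydro-1H-pyrrole-1-carboxylate A2. The bridged adduct of A1 and A2 would extrude its sulfone bridge cheletropically and leave racemic tert-butyl cis-5,6-dibromo-2,3,3a,7a-tetrahydro-1H-indole-1-carboxylate A3.
- Merits: the diene A1 is as symmetric as the aryne of the chosen plan, so the bromines are placed without a regiochemical question. No organometallic reagent meets a C–Br bond. Two C–C bonds and ring A form in one operation.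
- Weak points: A3 still carries four hydrogens more than the indole nucleus (H3a, H7a and one hydrogen each at C2 and C3). Two dehydrogenations are therefore needed on a substrate with two vinylic bromides and allylic ring-fusion hydrogens, where elimination and over-oxidation compete. A thiophene dioxide with only two halogens tends to dimerise, and this competes with addition to an only moderately electron-rich alkene such as A2. A1 is not an ordinary stock reagent and would have to be made and used promptly.
- Comparison: the step count is about equal to that of the chosen plan (diene preparation, cycloaddition, aromatisation in one or two operations, carbamate removal, C3 bromination). This road is better in avoiding cryogenic organolithium chemistry altogether. The chosen plan sets against it that ring A is aromatic from the first step, that the oxidation-level adjustment after its key step is a plain ketone reduction and dehydration, and that each of its steps has a close counterpart on the same substrate class. The cycloaddition of A1 with A2 and the exhaustive dehydrogenation of A3 would both have to be developed.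

Alternative 2: Three bonds are cut at once, C3a–C7a, C4–C5 and C6–C7, which dissolves ring A and ring B together into three alkynes.
- Forward step: CpCo(CO)2 would co-cyclise the tethered diyne N-(but-3-yn-1-yl)-N-ethynyl-4-methylbenzenesulfonamide A4 with bis(trimethylsilyl)acetylene A5 in a [2+2+2] cyclotrimerisation to 1-tosyl-5,6-bis(trimethylsilyl)indoline A6.
- Merits: high convergency and both rings in one step. The two silyl groups of A6 are placeholders that can be exchanged for halogen one after the other, so this road could reach unsymmetrical 5,6-dihalo patterns, which a symmetric aryne cannot.
- Weak points: two ipso-bromodesilylations are needed, the second on a ring already deactivated by the first bromine and in competition with protodesilylation. A6 is an indoline and still has to be dehydrogenated, brominated at C3 and detosylated. A4 contains a terminal ynamide whose preparation alone takes several steps. A5 must be used in large excess to suppress self-trimerisation of A4, and the cobalt complex is usually needed in high loading.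
- Comparison: the sequence is clearly longer than seven steps and gains nothing for a symmetric dibromide. Its one advantage, access to mixed halogen patterns, is not needed here.

Alternative 3: Only the C2–C3 bond is cut, which opens ring B to N-(4,5-dibromo-2-formylphenyl)formamide A7.
- Forward step: low-valent titanium made from TiCl3 and zinc dust would couple the aldehyde carbon of A7 reductively with its formamide carbon and deoxygenate, giving 5,6-dibromo-1H-indole A8 directly.
- Merits: no nitrogen protecting group is needed and A8 is one bromination from the target. A7 would come from 2-amino-4,5-dibromobenzaldehyde A9 by N-formylation, so counted from A9 the sequence would be three steps, fewer than the chosen plan.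
- Weak points: A9 is not a stock compound and tends to self-condense. Its preparation needs an arene nitration whose regiochemistry is not fixed by symmetry and a nitro reduction that spares C–Br. The formamide of A7 is the least reactive acyl partner in this oxo–amide coupling, so 2-unsubstituted indoles are its weakest case. The two aryl bromides of A7 would be heated with excess zinc and low-valent titanium, conditions under which reductive debromination is a real danger.
- Comparison: this road is shorter and ends in a free indole, which is a real advantage. The chosen plan sets against it that its substitution pattern is guaranteed by the symmetry of aryne 8 and not by a selective nitration, that no reducing metal meets the C–Br bonds, and that its ring-forming step has direct precedent with N-sulfonyl α-amino esters.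

Key step: step 3

Assumption: 3,4-dibromophenol (1) and methyl N-tosylglycinate (7) are treated as catalogue compounds, and the tosyl group of 7 serves as the nitrogen protecting group up to the last step.

## Route

Step 1
Reactants: 1 3,4-dibromophenol
Product: 2 4,5-dibromo-2-iodophenol
Conditions: NIS (1.0 equiv), TsOH·H2O (10 mol%), MeCN, 0 °C to rt
Reagents that add atoms: N-iodosuccinimide O=C1CCC(=O)N1I
Why: Electrophilic aromatic iodination; the hydroxyl group directs ortho because the para position carries bromine, and of the two ortho sites C6 is open and para to the C3 bromine whereas C2 is wedged between OH and Br, so the large iodine electrophile should enter at C6, and one equivalent of NIS together with the deactivation by the first iodine should hold the reaction at mono-iodination.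

Step 2
Reactants: 2 4,5-dibromo-2-iodophenol
Product: 6 4,5-dibromo-2-(trimethylsilyl)phenyl trifluoromethanesulfonate, via silyl ether 3 (not isolated), via aryllithium 4 (not isolated), via lithium phenoxide 5 (not isolated)
Conditions: HMDS (0.7 equiv), THF, reflux, then volatiles removed in vacuo; THF, n-BuLi (1.05 equiv), −100 to −80 °C; Tf2O (1.2 equiv), −100 to −80 °C; aq. NaHCO3
Reagents that add atoms: hexamethyldisilazane C[Si](C)(C)N[Si](C)(C)C; trifluoromethanesulfonic anhydride O=S(=O)(OS(=O)(=O)C(F)(F)F)C(F)(F)F
Why: Standard one-flask preparation of an o-silylaryl triflate: HMDS silylates the phenol, iodine–lithium exchange at −100 °C is far faster than bromine–lithium exchange and is helped by the ortho oxygen, aryllithium 4 undergoes the anionic 1,3 O-to-C silyl shift (retro-Brook rearrangement) to phenoxide 5, and Tf2O traps the phenoxide; 4 has no halogen ortho to lithium, so it cannot collapse to an aryne.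

Step 3
Reactants: 6 4,5-dibromo-2-(trimethylsilyl)phenyl trifluoromethanesulfonate; 7 methyl N-tosylglycinate
Product: 10 5,6-dibromo-1-tosylindolin-3-one, via 4,5-dibromobenzyne 8 (not isolated), via caesium aryl anion 9 (not isolated)
Conditions: CsF (3 equiv), 7 (1.5 equiv), dry THF, 65 °C, 6 (1.0 equiv) added slowly by syringe pump
Reagents that add atoms: none
Why: Fluoride attacks the silicon of 6 and triflate leaves in a 1,2-elimination that releases the symmetric aryne 8. The caesium salt of sulfonamide 7, whose N–H is the most acidic site present, adds through nitrogen to one aryne carbon, forming N1–C7a and the ortho aryl anion 9. Anion 9 attacks the ester carbonyl in a 5-exo-trig closure that forms C3–C3a and ring B, and the tetrahedral intermediate expels methoxide to give ketone 10. The closest known reaction type is the aryne N-arylation and intramolecular acylation annulation of N-sulfonyl α-amino esters to indolin-3-ones, the same logic that converts anthranilates into acridones. No stereocentre is formed. Regioselectivity is not needed because the two aryne carbons of 8 are equivalent; each is meta to one bromine and para to the other, so no bromine is ortho to the developing anion and no second elimination is possible, while the inductive pull of the bromines lowers the aryne LUMO and speeds the nitrogen addition. The step needs chemoselectivity for one aryne per glycinate and survival of the enolisable product, which rests on keeping 6 limiting and adding it slowly to an excess of 7 so that free aryne meets sulfonamide anion and not product enolate. It also needs acylation of 9 to outrun its protonation, which is why dry THF, a solvent without acidic C–H bonds, is chosen over MeCN.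

Step 4
Reactants: 10 5,6-dibromo-1-tosylindolin-3-one
Product: 11 (±)-5,6-dibromo-1-tosylindolin-3-ol
Conditions: NaBH4 (1.0 equiv), MeOH/THF (1:1), 0 °C; aq. NH4Cl
Reagents that add atoms: none
Why: Borohydride reduction of an aryl ketone; the aryl bromides and the sulfonamide are inert to NaBH4, and the new C3 stereocentre is formed as a racemate and left uncontrolled because step 5 erases it.

Step 5
Reactants: 11 (±)-5,6-dibromo-1-tosylindolin-3-ol
Product: 12 5,6-dibromo-1-tosyl-1H-indole
Conditions: TsOH·H2O (10 mol%), toluene, 80 °C
Reagents that add atoms: none
Why: Acid-catalysed E1 dehydration of an N-sulfonyl-3-hydroxyindoline through the benzylic cation; loss of the C2 proton creates the aromatic pyrrole ring, which makes the elimination irreversible, and the N-tosylindole is stable to the acid.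

Step 6
Reactants: 12 5,6-dibromo-1-tosyl-1H-indole
Product: 13 3,5,6-tribromo-1-tosyl-1H-indole
Conditions: Br2 (1.05 equiv), CH2Cl2, 0 °C to rt; aq. Na2S2O3
Reagents that add atoms: bromine BrBr
Why: Electrophilic aromatic bromination at C3, the most nucleophilic position of an N-sulfonylindole; the sulfonyl group and the two ring bromines damp the nucleus enough that the reaction should stop after one bromine and leave C2 and ring A untouched.

Step 7
Reactants: 13 3,5,6-tribromo-1-tosyl-1H-indole
Product: 14 3,5,6-tribromo-1H-indole
Conditions: Cs2CO3 (3 equiv), THF/MeOH (2:1), rt; work-up with pH 7 buffer, light excluded
Reagents that add atoms: none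
Why: Base-mediated N-desulfonylation; methoxide generated by Cs2CO3 attacks sulfur, the indolide leaves readily because three bromines stabilise it, and methanol protonates it; the C–Br bonds are inert to these conditions and no acid touches the 3-bromoindole.

## Compound list

1 | 3,4-dibromophenol | Oc1ccc(Br)c(Br)c1 | starting material
2 | 4,5-dibromo-2-iodophenol | Oc1cc(Br)c(Br)cc1I | intermediate
3 | (4,5-dibromo-2-iodophenoxy)trimethylsilane | C[Si](C)(C)Oc1cc(Br)c(Br)cc1I | intermediate
4 | [4,5-dibromo-2-(trimethylsilyloxy)phenyl]lithium | C[Si](C)(C)Oc1cc(Br)c(Br)cc1[Li] | intermediate
5 | lithium 4,5-dibromo-2-(trimethylsilyl)phenoxide | [Li+].[O-]c1cc(Br)c(Br)cc1[Si](C)(C)C | intermediate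
6 | 4,5-dibromo-2-(trimethylsilyl)phenyl trifluoromethanesulfonate | C[Si](C)(C)c1cc(Br)c(Br)cc1OS(=O)(=O)C(F)(F)F | intermediate
7 | methyl N-tosylglycinate | COC(=O)CNS(=O)(=O)c1ccc(C)cc1 | starting material
8 | 4,5-dibromobenzyne (1,2-dibromo-4,5-didehydrobenzene) | BrC1=CC#CC=C1Br | intermediate
9 | caesium 4,5-dibromo-2-[(2-methoxy-2-oxoethyl)(tosyl)amino]benzenide | [Cs+].COC(=O)CN(c1cc(Br)c(Br)c[c-]1)S(=O)(=O)c1ccc(C)cc1 | intermediate
10 | 5,6-dibromo-1-tosylindolin-3-one | O=C1CN(S(=O)(=O)c2ccc(C)cc2)c2cc(Br)c(Br)cc12 | intermediate
11 | (±)-5,6-dibromo-1-tosylindolin-3-ol (racemic at C3) | OC1CN(S(=O)(=O)c2ccc(C)cc2)c2cc(Br)c(Br)cc12 | intermediate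
12 | 5,6-dibromo-1-tosyl-1H-indole | Cc1ccc(cc1)S(=O)(=O)n1ccc2cc(Br)c(Br)cc21 | intermediate
13 | 3,5,6-tribromo-1-tosyl-1H-indole | Cc1ccc(cc1)S(=O)(=O)n1cc(Br)c2cc(Br)c(Br)cc21 | intermediate
14 | 3,5,6-tribromo-1H-indole | Brc1cc2[nH]cc(Br)c2cc1Br | target

## Step count and risk assessment

Total step count: 7. Longest linear sequence: 7 steps (1 to 14); 7 enters as a purchased compound in step 3.

**Step 3 (key step).** Two processes threaten it. The first is over-arylation and self-condensation of the product: the C2 methylene of 10 lies between nitrogen and the ketone, its enolate is an aromatic 3-oxidoindole, and this enolate can compete with the sulfonamide anion for the aryne. The second is premature protonation of aryl anion 9 by adventitious water or by the N–H of 7, which would stop the sequence after N-arylation. The fallback sets out from 6 and 7 and rejoins the route at 10. The aryne is generated with CsF in MeCN containing tert-butanol, so that 9 is protonated deliberately. This is the ordinary aryne N-arylation of a sulfonamide and should give methyl N-(3,4-dibromophenyl)-N-tosylglycinate F1, which is neither nucleophilic nor readily enolised under these conditions. Saponification (LiOH, THF/H2O) would give N-(3,4-dibromophenyl)-N-tosylglycine F2. Intramolecular Friedel–Crafts acylation (P2O5/MeSO3H, 50 °C) would then close C3–C3a ortho to nitrogen at the unhindered position para to the 3-bromine, which corresponds to the 5,6-dibromo pattern of 10.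

**Step 2.** The halogen–metal exchange may lose chemoselectivity: bromine–lithium exchange or intermolecular halogen scrambling can compete if the retro-Brook shift lags behind, and the 1-iodobutane formed can alkylate 4 or 5 if the temperature rises. The fallback sets out from 3 (made from 2 with HMDS as in step 2 and freed of volatiles) and rejoins the route at 6. Iodine–magnesium exchange with i-PrMgCl·LiCl (THF, −40 °C), which leaves aryl bromides untouched, would be followed by C-silylation of the aryl Grignard reagent with TMSCl on warming, giving [4,5-dibromo-2-(trimethylsilyl)phenoxy]trimethylsilane F3. K2CO3 in MeOH would cleave only the O–Si bond to 4,5-dibromo-2-(trimethylsilyl)phenol F4, and Tf2O/pyridine in CH2Cl2 at 0 °C would give 6.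

**Step 6.** Bromination may be sluggish because the sulfonyl group and two bromines deactivate the nucleus, and forcing it may erode selectivity through attack at C2 or addition across C2=C3. The fallback sets out from 12 and rejoins the route at 14, with the order of the last two operations reversed. Cs2CO3 in THF/MeOH would remove the tosyl group first to give 5,6-dibromo-1H-indole F5, whose free pyrrole ring is far more nucleophilic. NBS (1.0 equiv) in DMF at 0 °C would then brominate C3 and give 14 directly.

**Step 5.** Ionisation of the benzylic alcohol may be slow, because the cation is destabilised by the two bromines and by the electron-poor sulfonamide nitrogen; the result would be incomplete conversion or ether formation between two molecules of 11. The fallback sets out from 11 and rejoins the route at 12, replacing the acid-mediated E1 path by activation and base-mediated elimination. MsCl/Et3N in CH2Cl2 at 0 °C would give (±)-5,6-dibromo-1-tosylindolin-3-yl methanesulfonate F6, and DBU at rt would remove the C2 proton with loss of mesylate, driven by aromatisation.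

## Further compounds

F1 | step 3 | methyl N-(3,4-dibromophenyl)-N-tosylglycinate | COC(=O)CN(c1ccc(Br)c(Br)c1)S(=O)(=O)c1ccc(C)cc1
F2 | step 3 | N-(3,4-dibromophenyl)-N-tosylglycine | OC(=O)CN(c1ccc(Br)c(Br)c1)S(=O)(=O)c1ccc(C)cc1
F3 | step 2 | [4,5-dibromo-2-(trimethylsilyl)phenoxy]trimethylsilane | C[Si](C)(C)Oc1cc(Br)c(Br)cc1[Si](C)(C)C
F4 | step 2 | 4,5-dibromo-2-(trimethylsilyl)phenol | C[Si](C)(C)c1cc(Br)c(Br)cc1O
F5 | step 6 | 5,6-dibromo-1H-indole | Brc1cc2[nH]ccc2cc1Br
F6 | step 5 | (±)-5,6-dibromo-1-tosylindolin-3-yl methanesulfonate | CS(=O)(=O)OC1CN(S(=O)(=O)c2ccc(C)cc2)c2cc(Br)c(Br)cc12
A1 | alternative 1 | 3,4-dibromothiophene 1,1-dioxide | O=S1(=O)C=C(Br)C(Br)=C1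
A2 | alternative 1 | tert-butyl 2,3-dihydro-1H-pyrrole-1-carboxylate | CC(C)(C)OC(=O)N1CCC=C1
A3 | alternative 1 | tert-butyl cis-5,6-dibromo-2,3,3a,7a-tetrahydro-1H-indole-1-carboxylate (racemic, one enantiomer drawn) | O=C(OC(C)(C)C)N1CC[C@H]2C=C(Br)C(Br)=C[C@@H]12
A4 | alternative 2 | N-(but-3-yn-1-yl)-N-ethynyl-4-methylbenzenesulfonamide | C#CCCN(C#C)S(=O)(=O)c1ccc(C)cc1
A5 | alternative 2 | bis(trimethylsilyl)acetylene | C[Si](C)(C)C#C[Si](C)(C)C
A6 | alternative 2 | 1-tosyl-5,6-bis(trimethylsilyl)indoline | Cc1ccc(cc1)S(=O)(=O)N1CCc2cc([Si](C)(C)C)c([Si](C)(C)C)cc21
A7 | alternative 3 | N-(4,5-dibromo-2-formylphenyl)formamide | O=CNc1cc(Br)c(Br)cc1C=O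
A8 | alternative 3 | 5,6-dibromo-1H-indole | Brc1cc2[nH]ccc2cc1Br
A9 | alternative 3 | 2-amino-4,5-dibromobenzaldehyde | Nc1cc(Br)c(Br)cc1C=O
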